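**Plan**

- Retrosynthesis: remove the three benzyl groups; cut C3–O back to C3–Si and then to C3–H plus an O1–SiEt2H ether; cut the two vanilloyl ester C–O bonds at O4 and O5; cut C5–O and C4–O back to a cyclohex-3-ene (through a γ-lactone and an epoxide); cut the two ring C–C bonds of a butadiene/2-acyloxyacrolein Diels–Alder adduct.
- Forward: the Diels–Alder closes the carbocycle and sets C1; an epoxide and then a γ-lactone are closed and reopened to place O4 and O5; both esters are put on; the O1–Si–C3 oxasilolane closes in the key step and is opened by oxidation; hydrogenolysis ends the route.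
- Enabling feature: in the chair of the 3-deoxy-4,5-diester the axial O1 and one C3–H are cis-1,3-diaxial (O1–C1–C2–C3–H), so silicon on O1 can bridge C1 and C3 in a five-membered 1-oxa-2-silacyclopentane; the other γ C–H (C5–H) is tertiary and acyloxy-substituted.
- Stereochemistry: C1 from the chiral ammonium catalyst of the Diels–Alder; C4 from epoxidation directed by the 1-OH; C5 from SN2 inversion by the C1 carboxyl in the lactonisation; C3 from the cis tether and retentive C–Si oxidation.

Key step: step 13

Remark: quinic acid numbering is used throughout (C1 bears OH and the carboxyl; O3 and O4 are cis to O1, O5 is trans to O1 and cis to the carboxyl); the target is the 4,5-diester in this numbering.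

Assumption: the ammonium-salt catalyst of step 3 is taken to show the same facial sense with butadiene as with other dienes; whichever catalyst enantiomer (L,L- or D,D-derived) gives the (S)-aldehyde is used.

**Route**

Step 1
Reactants: 1 2,2-dimethyl-1,3-dioxan-5-one; 2 4-methoxybenzoyl chloride
Product: 3 2,2-dimethyl-4H-1,3-dioxin-5-yl 4-methoxybenzoate
Conditions: KHMDS, THF, −78 °C; then 2, −78 → 0 °C
Reagents that add atoms: none
Why: O-acylation of the potassium enolate of the symmetric dioxanone by the acid chloride (enolate O-acylation) gives the enol ester that is the masked 2-acyloxyacrolein.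

Step 2
Reactants: 3 2,2-dimethyl-4H-1,3-dioxin-5-yl 4-methoxybenzoate
Product: 4 2-[(4-methoxybenzoyl)oxy]prop-2-enal (2-anisoyloxyacrolein)
Conditions: toluene, 110 °C, acetone distilled off; used at once
Reagents that add atoms: none
Why: a thermal retro-hetero-Diels–Alder reaction of the 4H-1,3-dioxin expels acetone and releases the 2-acyloxyacrolein, the standard access to this dienophile class.

Step 3
Reactants: 4 2-[(4-methoxybenzoyl)oxy]prop-2-enal; 5 buta-1,3-diene
Product: 6 (S)-1-formylcyclohex-3-en-1-yl 4-methoxybenzoate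
Conditions: triamine from LiAlH4 reduction of H-L-Phe-L-Leu pyrrolidide (10 mol %), C6F5SO3H (27.5 mol %), 5 (5 equiv), EtNO2, rt, sealed tube
Reagents that add atoms: none
Why: iminium activation of the α-acyloxyacrolein by the chiral primary ammonium salt lowers the LUMO and shields one face, so the Diels–Alder reaction with the symmetric diene (no regio- or endo/exo issue) should close the cyclohexene and set the C1 quaternary centre as (S) under catalyst control.

Step 4
Reactants: 6 (S)-1-formylcyclohex-3-en-1-yl 4-methoxybenzoate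
Product: 7 (S)-1-[(4-methoxybenzoyl)oxy]cyclohex-3-ene-1-carboxylic acid
Conditions: NaClO2, NaH2PO4, 2-methylbut-2-ene, t-BuOH/H2O, 0 °C → rt
Reagents that add atoms: sodium chlorite, [Na+].[O-]Cl=O
Why: the Pinnick oxidation converts the aldehyde into the acid while the scavenger removes hypochlorite, so neither the ring alkene nor the quaternary centre is touched.

Step 5
Reactants: 7 (S)-1-[(4-methoxybenzoyl)oxy]cyclohex-3-ene-1-carboxylic acid
Product: 9 methyl (S)-1-hydroxycyclohex-3-ene-1-carboxylate, via O-anisoyl methyl ester 8 (not isolated)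
Conditions: MeI, K2CO3, DMF, rt; then NaOMe (0.3 equiv), MeOH, rt → 40 °C
Reagents that add atoms: iodomethane, CI
Why: carboxylate alkylation followed by Zemplén-type methoxide transesterification should remove the anisoyl group as methyl anisate, the methyl ester being degenerate in methanol, and so free the tertiary 1-OH without affecting C1.

Step 6
Reactants: 9 methyl (S)-1-hydroxycyclohex-3-ene-1-carboxylate
Product: 10 methyl (1S,3S,6R)-3-hydroxy-7-oxabicyclo[4.1.0]heptane-3-carboxylate (epoxide cis to the hydroxyl)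
Conditions: VO(acac)2 (5 mol %), t-BuOOH (decane), CH2Cl2, 0 °C → rt
Reagents that add atoms: tert-butyl hydroperoxide, CC(C)(C)OO
Why: in the vanadium-catalysed hydroxyl-directed epoxidation the vanadium-bound homoallylic alkoxide delivers the peroxide oxygen to the alkene face syn to the 1-OH, which sets C4–O cis to O1 (final) and C5–O cis to O1 (to be inverted in step 7).

Step 7
Reactants: 10 methyl (1S,3S,6R)-3-hydroxy-7-oxabicyclo[4.1.0]heptane-3-carboxylate
Product: 12 (1S,4R,5R)-1,4-dihydroxy-6-oxabicyclo[3.2.1]octan-7-one (3-deoxyquinide), via epoxy acid 11 (not isolated)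
Conditions: LiOH, THF/H2O, 0 °C; then 1 M H2SO4 to pH 2, rt
Reagents that add atoms: lithium hydroxide, [Li+].[OH-]
Why: after saponification the carboxyl group opens the protonated epoxide in a 5-exo, trans-diaxial (Fürst–Plattner) epoxy-acid lactonisation that is only possible at C5 from the face anti to the epoxide oxygen, so C5 is inverted (O5 cis to the carboxyl) while O4 stays cis to O1.

Step 8
Reactants: 12 (1S,4R,5R)-1,4-dihydroxy-6-oxabicyclo[3.2.1]octan-7-one
Product: 14 benzyl (1S,3R,4R)-1,3,4-trihydroxycyclohexane-1-carboxylate (benzyl 3-deoxyquinate), via caesium 3-deoxyquinate 13 (not isolated)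
Conditions: CsOH·H2O (1.0 equiv), THF/H2O, 0 °C → rt; evaporate; BnBr, DMF, rt
Reagents that add atoms: caesium hydroxide, [Cs+].[OH-]; benzyl bromide, BrCc1ccccc1
Why: hydroxide opens the bridged γ-lactone and the caesium carboxylate is then alkylated by benzyl bromide in an SN2 esterification that leaves the neutral hydroxyls and all stereocentres untouched.

Step 9
Reactants: 15 vanillic acid
Product: 17 4-(benzyloxy)-3-methoxybenzoic acid, via benzyl 4-(benzyloxy)-3-methoxybenzoate 16 (not isolated)
Conditions: BnBr (2.2 equiv), K2CO3, DMF, 60 °C; then aq NaOH, MeOH, reflux; HCl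
Reagents that add atoms: benzyl bromide, BrCc1ccccc1; sodium hydroxide, [Na+].[OH-]
Why: Williamson benzylation of phenol and carboxylate followed by saponification of the benzyl ester leaves the phenol masked as a benzyl ether that hydrogenolysis removes at the end.

Step 10
Reactants: 17 4-(benzyloxy)-3-methoxybenzoic acid
Product: 18 4-(benzyloxy)-3-methoxybenzoyl chloride
Conditions: (COCl)2, DMF (cat.), CH2Cl2, 0 °C → rt; used crude
Reagents that add atoms: oxalyl chloride, ClC(=O)C(Cl)=O
Why: Vilsmeier-type activation with oxalyl chloride and catalytic DMF converts the acid into its chloride under conditions that do not touch the benzyl ether.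

Step 11
Reactants: 14 benzyl 3-deoxyquinate; 18 4-(benzyloxy)-3-methoxybenzoyl chloride
Product: 19 benzyl 3-deoxy-4,5-di-O-[4-(benzyloxy)-3-methoxybenzoyl]quinate
Conditions: 18 (2.3 equiv), pyridine, DMAP (cat.), CH2Cl2, 0 °C → rt
Reagents that add atoms: none
Why: DMAP-assisted Einhorn acylation should esterify the two equatorial secondary hydroxyls O4 and O5, whereas the tertiary 1-OH, hindered and deactivated by the geminal ester, should stay free at this stoichiometry.

Step 12
Reactants: 19 benzyl 3-deoxy-4,5-di-O-[4-(benzyloxy)-3-methoxybenzoyl]quinate; 20 diethylsilane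
Product: 21 benzyl 3-deoxy-1-O-(diethylsilyl)-4,5-di-O-[4-(benzyloxy)-3-methoxybenzoyl]quinate
Conditions: 20 (1.5 equiv), [Ir(cod)OMe]2 (0.5 mol %), THF, rt → 50 °C; volatiles removed, used crude
Reagents that add atoms: none
Why: iridium-catalysed dehydrogenative Si–O coupling of the tertiary alcohol with the dihydrosilane gives the (hydrido)silyl ether with loss of H2 under base-free conditions that the esters and benzyl ethers tolerate.

Step 13
Reactants: 21 benzyl 3-deoxy-1-O-(diethylsilyl)-4,5-di-O-[4-(benzyloxy)-3-methoxybenzoyl]quinate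
Product: 22 benzyl 3-deoxy-3-C,1-O-(diethylsilanediyl)-4,5-di-O-[4-(benzyloxy)-3-methoxybenzoyl]quinate (bridging oxasilolane)
Conditions: [Ir(cod)OMe]2 (4 mol %), 3,4,7,8-tetramethyl-1,10-phenanthroline (9 mol %), norbornene (1.5 equiv), THF, 100–120 °C, sealed tube; used crude
Reagents that add atoms: none
Why: Proposed new method: Si–H oxidative addition to the iridium–phenanthroline centre and hydrogen transfer to norbornene should give an iridium silyl that cleaves the axial C3–H bond lying cis-1,3-diaxial to O1 through a six-membered iridacycle and then forms the C3–Si bond by reductive elimination. The closest known reaction is the iridium/phenanthroline-catalysed γ-C–H silylation of (hydrido)silyl ethers to oxasilolanes on the way to 1,3-diols, which is established for primary and unstrained secondary C–H bonds but not for a transannular diaxial C–H of an ester-laden cyclohexane. The ring closed is a five-membered 1-oxa-2-silacyclopentane (O1–Si–C3–C2–C1), closed at the C3–Si bond and bridging the chair as a 6-oxa-7-silabicyclo[3.2.1]octane. The new C3 stereocentre is fixed by the tether, since only the C3–H on the O1 face can reach silicon and C–H cleavage and C–Si formation go with retention, so silicon (later O3) is cis to O1. The step needs site selectivity over the other γ-hydrogen (C5–H), over aryl and benzylic C–H bonds and over Si–H addition to the ester carbonyls; the ground-state chair with O1 axial and CO2Bn, O4 and O5 equatorial, the tertiary, acyloxy-substituted nature of C5, the absence of a five-membered path to any aryl C–H and the hydrogen acceptor should secure it.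

Step 14
Reactants: 22 bridging oxasilolane
Product: 23 benzyl 4,5-di-O-[4-(benzyloxy)-3-methoxybenzoyl]quinate
Conditions: 30% H2O2, KF, KHCO3, THF/MeOH, 0 °C → rt
Reagents that add atoms: hydrogen peroxide, OO
Why: in the Tamao–Fleming oxidation fluoride-activated silicon takes up hydroperoxide, C3 migrates from Si to O with retention and the Si–O bonds hydrolyse, which should give the 3-OH cis to the 1-OH, the cold buffered medium being chosen to limit O4→O3 acyl migration.

Step 15
Reactants: 23 benzyl 4,5-di-O-[4-(benzyloxy)-3-methoxybenzoyl]quinate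
Product: 24 burkinabin C, (1S,3R,4R,5R)-1,3-dihydroxy-4,5-bis[(4-hydroxy-3-methoxybenzoyl)oxy]cyclohexane-1-carboxylic acid
Conditions: H2 (1 atm), 10% Pd/C, EtOAc/THF, rt
Reagents that add atoms: none
Why: hydrogenolysis over palladium cleaves the benzyl ester and both aryl benzyl ethers under neutral conditions that cannot trigger acyl migration and leave the aryl esters and all four stereocentres intact.

**Compound list**

1 | 2,2-dimethyl-1,3-dioxan-5-one | CC1(C)OCC(=O)CO1 | starting material
2 | 4-methoxybenzoyl chloride | COc1ccc(cc1)C(Cl)=O | starting material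
3 | 2,2-dimethyl-4H-1,3-dioxin-5-yl 4-methoxybenzoate | COc1ccc(cc1)C(=O)OC1=COC(C)(C)OC1 | intermediate
4 | 2-[(4-methoxybenzoyl)oxy]prop-2-enal | COc1ccc(cc1)C(=O)OC(=C)C=O | intermediate
5 | buta-1,3-diene | C=CC=C | starting material
6 | (S)-1-formylcyclohex-3-en-1-yl 4-methoxybenzoate | C1=CCC[C@@](OC(=O)c2ccc(OC)cc2)(C=O)C1 | intermediate
7 | (S)-1-[(4-methoxybenzoyl)oxy]cyclohex-3-ene-1-carboxylic acid | C1=CCC[C@@](OC(=O)c2ccc(OC)cc2)(C(=O)O)C1 | intermediate
8 | methyl (S)-1-[(4-methoxybenzoyl)oxy]cyclohex-3-ene-1-carboxylate | C1=CCC[C@@](OC(=O)c2ccc(OC)cc2)(C(=O)OC)C1 | intermediate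
9 | methyl (S)-1-hydroxycyclohex-3-ene-1-carboxylate | C1=CCC[C@@](O)(C(=O)OC)C1 | intermediate
10 | methyl (1S,3S,6R)-3-hydroxy-7-oxabicyclo[4.1.0]heptane-3-carboxylate | O1[C@@H]2CC[C@@](O)(C(=O)OC)C[C@@H]21 | intermediate
11 | (1S,3S,6R)-3-hydroxy-7-oxabicyclo[4.1.0]heptane-3-carboxylic acid | O1[C@@H]2CC[C@@](O)(C(=O)O)C[C@@H]21 | intermediate
12 | (1S,4R,5R)-1,4-dihydroxy-6-oxabicyclo[3.2.1]octan-7-one (3-deoxyquinide) | O[C@@H]1CC[C@]2(O)C[C@H]1OC2=O | intermediate
13 | caesium (1S,3R,4R)-1,3,4-trihydroxycyclohexane-1-carboxylate | O[C@@H]1CC[C@@](O)(C(=O)[O-])C[C@H]1O.[Cs+] | intermediate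
14 | benzyl (1S,3R,4R)-1,3,4-trihydroxycyclohexane-1-carboxylate (benzyl 3-deoxyquinate) | O[C@@H]1CC[C@@](O)(C(=O)OCc2ccccc2)C[C@H]1O | intermediate
15 | vanillic acid | COc1cc(C(=O)O)ccc1O | starting material
16 | benzyl 4-(benzyloxy)-3-methoxybenzoate | COc1cc(ccc1OCc1ccccc1)C(=O)OCc1ccccc1 | intermediate
17 | 4-(benzyloxy)-3-methoxybenzoic acid | COc1cc(ccc1OCc1ccccc1)C(=O)O | intermediate
18 | 4-(benzyloxy)-3-methoxybenzoyl chloride | COc1cc(ccc1OCc1ccccc1)C(Cl)=O | intermediate
19 | benzyl 3-deoxy-4,5-di-O-[4-(benzyloxy)-3-methoxybenzoyl]quinate | COc2cc(ccc2OCc3ccccc3)C(=O)O[C@@H]1CC[C@@](O)(C(=O)OCc2ccccc2)C[C@H]1OC(=O)c2ccc(OCc3ccccc3)c(OC)c2 | intermediate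
20 | diethylsilane | CC[SiH2]CC | starting material
21 | benzyl 3-deoxy-1-O-(diethylsilyl)-4,5-di-O-[4-(benzyloxy)-3-methoxybenzoyl]quinate | COc2cc(ccc2OCc3ccccc3)C(=O)O[C@@H]1CC[C@@](O[SiH](CC)CC)(C(=O)OCc2ccccc2)C[C@H]1OC(=O)c2ccc(OCc3ccccc3)c(OC)c2 | intermediate
22 | benzyl 3-deoxy-3-C,1-O-(diethylsilanediyl)-4,5-di-O-[4-(benzyloxy)-3-methoxybenzoyl]quinate | COc2cc(ccc2OCc3ccccc3)C(=O)O[C@@H]1[C@H]4C[C@@](O[Si]4(CC)CC)(C(=O)OCc2ccccc2)C[C@H]1OC(=O)c2ccc(OCc3ccccc3)c(OC)c2 | intermediate
23 | benzyl 4,5-di-O-[4-(benzyloxy)-3-methoxybenzoyl]quinate | COc2cc(ccc2OCc3ccccc3)C(=O)O[C@@H]1[C@H](O)C[C@@](O)(C(=O)OCc2ccccc2)C[C@H]1OC(=O)c2ccc(OCc3ccccc3)c(OC)c2 | intermediate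
24 | burkinabin C | COc1cc(C(=O)O[C@@H]2[C@H](O)C[C@@](O)(C(=O)O)C[C@H]2OC(=O)c2ccc(O)c(OC)c2)ccc1O | target

**Step count**

Total: 15 steps. Longest linear sequence: 13 steps (steps 1–8 and 11–15, from 2,2-dimethyl-1,3-dioxan-5-one); steps 9–10 are a two-step side branch.

**Steps most likely to fail**

1. Step 13. The iridium silyl may not reach or cleave the transannular C3–H bond through the strained bridged transition state. The Si–H bond could then add across the neighbouring benzyl ester carbonyl, or the silyl ether could be lost by redistribution. The fallback uses known chemistry only, sets out from 7 and returns at 24.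
   - Iodolactonisation of 7 (I2, KI, NaHCO3, H2O/CH2Cl2) should give 4-iodo-7-oxo-6-oxabicyclo[3.2.1]octan-1-yl 4-methoxybenzoate F1, with O5 cis to the carboxyl carbon and iodine trans to O5.
   - DBU (toluene, 80 °C) should eliminate HI to 7-oxo-6-oxabicyclo[3.2.1]oct-3-en-1-yl 4-methoxybenzoate F2.
   - Catalytic OsO4/NMO should dihydroxylate the exo face, anti to the lactone bridge, to 1-O-(4-methoxybenzoyl)quinide F3, in which O3 and O4 are both cis to O1.
   - Bu2SnO (toluene, reflux) should give its 3,4-O-dibutylstannylene acetal F4, which BnBr/CsF (DMF) alkylates at the equatorial O3 to 3-O-benzyl-1-O-(4-methoxybenzoyl)quinide F5.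
   - CsOH (2.2 equiv, THF/H2O) then opens the lactone and cleaves the anisoate to caesium 3-O-benzylquinate F6, and BnBr (2.3 equiv, DMF) gives benzyl 3-O-benzylquinate F7.
   - Acylation with 18 (pyridine, DMAP) gives benzyl 3-O-benzyl-4,5-di-O-[4-(benzyloxy)-3-methoxybenzoyl]quinate F8, and hydrogenolysis (H2, Pd/C) of its four benzyl groups leads directly to 24.

2. Step 14. Under basic peroxide the 4-O-acyl group may migrate to the freshly freed cis-3-OH, or the aryl esters may be perhydrolysed, before the hindered secondary C–Si bond is oxidised. The fallback sets out from 22 and returns at 23. HF·pyridine (THF, 0 °C) should cleave the Si–O1 bond to give benzyl 3-deoxy-3-C-[diethyl(fluoro)silyl]-4,5-di-O-[4-(benzyloxy)-3-methoxybenzoyl]quinate F9. This fluorosilane is then oxidised with retention by mCPBA/KF in DMF, a weakly acidic two-stage peracid protocol in which no alkoxide at O3 is formed.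

3. Step 3. Unactivated butadiene may add to the iminium ion too slowly, so that polymerisation of the acrolein and the uncatalysed background reaction erode yield and enantiomeric purity. The fallback sets out from 4 and 5 and returns at 7. A thermal Diels–Alder reaction (toluene, 90 °C, sealed tube, BHT) should give racemic 1-formylcyclohex-3-en-1-yl 4-methoxybenzoate F10. Pinnick oxidation gives racemic 1-[(4-methoxybenzoyl)oxy]cyclohex-3-ene-1-carboxylic acid F11. Classical resolution then proceeds by crystallisation of the 1-phenylethylammonium salt of the (S)-acid F12; the resolving base and its enantiomer would be fixed by screening. Acidification of the salt returns 7.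

**Further compounds**

F1 | step 13 | 4-iodo-7-oxo-6-oxabicyclo[3.2.1]octan-1-yl 4-methoxybenzoate (iodine trans to the lactone oxygen) | I[C@@H]1CC[C@]2(OC(=O)c3ccc(OC)cc3)C[C@H]1OC2=O
F2 | step 13 | 7-oxo-6-oxabicyclo[3.2.1]oct-3-en-1-yl 4-methoxybenzoate | C1=CC[C@]2(OC(=O)c3ccc(OC)cc3)C[C@H]1OC2=O
F3 | step 13 | 1-O-(4-methoxybenzoyl)quinide | O[C@@H]1[C@H](O)C[C@]2(OC(=O)c3ccc(OC)cc3)C[C@H]1OC2=O
F4 | step 13 | 3,4-O-dibutylstannylene acetal of 1-O-(4-methoxybenzoyl)quinide | CCCC[Sn]1(CCCC)O[C@@H]2[C@H](O1)C[C@]3(OC(=O)c4ccc(OC)cc4)C[C@H]2OC3=O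
F5 | step 13 | 3-O-benzyl-1-O-(4-methoxybenzoyl)quinide | O[C@@H]1[C@H](OCc2ccccc2)C[C@]2(OC(=O)c3ccc(OC)cc3)C[C@H]1OC2=O
F6 | step 13 | caesium 3-O-benzylquinate | O[C@@H]1[C@H](OCc2ccccc2)C[C@@](O)(C(=O)[O-])C[C@H]1O.[Cs+]
F7 | step 13 | benzyl 3-O-benzylquinate | O[C@@H]1[C@H](OCc2ccccc2)C[C@@](O)(C(=O)OCc2ccccc2)C[C@H]1O
F8 | step 13 | benzyl 3-O-benzyl-4,5-di-O-[4-(benzyloxy)-3-methoxybenzoyl]quinate | COc2cc(ccc2OCc3ccccc3)C(=O)O[C@@H]1[C@H](OCc2ccccc2)C[C@@](O)(C(=O)OCc2ccccc2)C[C@H]1OC(=O)c2ccc(OCc3ccccc3)c(OC)c2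
F9 | step 14 | benzyl 3-deoxy-3-C-[diethyl(fluoro)silyl]-4,5-di-O-[4-(benzyloxy)-3-methoxybenzoyl]quinate | COc2cc(ccc2OCc3ccccc3)C(=O)O[C@@H]1[C@H]([Si](F)(CC)CC)C[C@@](O)(C(=O)OCc2ccccc2)C[C@H]1OC(=O)c2ccc(OCc3ccccc3)c(OC)c2
F10 | step 3 | racemic 1-formylcyclohex-3-en-1-yl 4-methoxybenzoate | C1=CCCC(OC(=O)c2ccc(OC)cc2)(C=O)C1
F11 | step 3 | racemic 1-[(4-methoxybenzoyl)oxy]cyclohex-3-ene-1-carboxylic acid | C1=CCCC(OC(=O)c2ccc(OC)cc2)(C(=O)O)C1
F12 | step 3 | 1-phenylethylammonium (S)-1-[(4-methoxybenzoyl)oxy]cyclohex-3-ene-1-carboxylate (the amine, the single enantiomer that crystallises this acid, is drawn without its configuration) | C1=CCC[C@@](OC(=O)c2ccc(OC)cc2)(C(=O)[O-])C1.CC([NH3+])c1ccccc1
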